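**Retrosynthetic overview**
- The target comes from O-methylation of the ring A phenol of its 4-O-demethyl triol, a sinapyl/coniferyl 8–5' neolignan.
- The triol comes from one hydride reduction of a phenylcoumaran that carries C9 as an N-acyl camphorsultam and C9' as a methyl ester; the auxiliary is released.
- The phenylcoumaran comes from a single oxidative 8–5' cross-coupling of N-sinapoyl-(2R)-bornane-10,2-sultam with methyl ferulate. The C8–C5' bond forms first, then the C7–O bond closes on the quinone methide; this makes the only new ring (the dihydrofuran ring) and both stereocentres.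
- The N-sinapoyl sultam comes from methyl sinapate and (2R)-bornane-10,2-sultam.

Assumption: methyl sinapate and methyl ferulate are bought as catalogue items (each is otherwise one Fischer esterification of the very cheap acid).
Assumption: the sinapoyl sultam reacts with the usual Oppolzer facial sense (new bond on the Cα Re face of the (2R)-sultam derivative); this fixes which sultam antipode is used and is to be confirmed by X-ray or CD of the coupling product at the first run.

**Step 1**
Reactants: 1 methyl sinapate [methyl (E)-3-(4-hydroxy-3,5-dimethoxyphenyl)prop-2-enoate]; 2 (2R)-bornane-10,2-sultam [(1S)-(−)-2,10-camphorsultam]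
Product: 3 (2R)-N-[(E)-3-(4-hydroxy-3,5-dimethoxyphenyl)prop-2-enoyl]bornane-10,2-sultam (N-sinapoyl sultam)
Conditions: 2 (1.1 equiv), AlMe3 (2.3 equiv), toluene, 0 °C → rt; then 1, 80 °C, 12 h; 1 M HCl work-up
Reagents that add atoms: none
Why: Weinreb-type aminolysis, in which AlMe3 turns the weakly nucleophilic sultam N–H into an Al–N amide (and the phenol into an aluminium phenoxide, so no protecting group is needed) that attacks the ester carbonyl in a 1,2 sense and expels methoxide; no stereocentre is formed and the E-alkene is untouched.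

**Step 2**
Reactants: 3 N-sinapoyl sultam; 4 methyl ferulate [methyl (E)-3-(4-hydroxy-3-methoxyphenyl)prop-2-enoate]
Product: 8 (2R)-N-{[(2R,3R)-2-(4-hydroxy-3,5-dimethoxyphenyl)-7-methoxy-5-[(E)-3-methoxy-3-oxoprop-1-enyl]-2,3-dihydrobenzofuran-3-yl]carbonyl}bornane-10,2-sultam, via sinapoyl sultam phenoxyl radical 5 (not isolated), via methyl ferulate phenoxyl radical 6 (not isolated), via 8–5' quinone methide 7 (not isolated)
Conditions: 4 (4 equiv), Ag2O (3 equiv), dry benzene–acetone 2:1, rt, dark, N2; 3 added by syringe pump over 8 h, then 12 h; SiO2 chromatography and recrystallisation to remove the minor (2S,3S) diastereomer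
Reagents that add atoms: none
Why: Proposed new method: Ag2O takes one electron from each phenol, and slow addition keeps radical 5 dilute in a pool of radical 6, so 5 is intercepted at C8 by C5 of 6 (both ortho positions of 5 carry OMe, so this is its only coupling mode that can end in a phenylcoumaran); the auxiliary (s-cis acyl, C=O anti to SO2, lower sulfonyl oxygen shielding the Cα Si face) directs the new C8–C5' bond to the Cα Re face and so sets C8, and the ortho-phenol then adds to quinone methide 7 (intramolecular oxa-Michael, 5-exo) trans to the acyl group and so sets C7; the closest known chemistry is the Ag2O-mediated biomimetic 8–5' dehydrodimerisation of ferulates, including its chiral-amide-directed homodimer version, and because the auxiliary is still attached any minor isomer is a separable diastereomer.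

**Step 3**
Reactants: 8 phenylcoumaran acyl sultam methyl ester
Product: 9 4-[(2R,3S)-3-(hydroxymethyl)-5-[(E)-3-hydroxyprop-1-enyl]-7-methoxy-2,3-dihydrobenzofuran-2-yl]-2,6-dimethoxyphenol [(7R,8S)-4-O-demethyl triol]
Conditions: iBu2AlH (DIBAL-H, 10 equiv), THF–toluene, −78 → 0 °C, 3 h; aq. KNaC4H4O6 (potassium sodium tartrate) work-up; sultam 2 recovered
Reagents that add atoms: none
Why: Hydride reduction, in which excess iBu2AlH adds 1,2 to the cinnamate ester to give the allylic alcohol and reduces the activated N-acyl sultam through the aldehyde to the primary alcohol with release of the auxiliary; C8 stops being enolisable and both stereocentres are carried through unchanged.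

**Step 4**
Reactants: 9 (7R,8S)-4-O-demethyl triol
Product: 10 (−)-(7R,8S,7'E)-3,4,5,5'-tetramethoxy-4',7-epoxy-8,3'-neolign-7'-ene-9,9'-diol [(E)-3-[(2R,3S)-3-(hydroxymethyl)-7-methoxy-2-(3,4,5-trimethoxyphenyl)-2,3-dihydrobenzofuran-5-yl]prop-2-en-1-ol]
Conditions: MeI (1.5 equiv), K2CO3 (2 equiv), acetone, rt → 40 °C, 12 h
Reagents that add atoms: iodomethane, CI
Why: Williamson ether synthesis, in which K2CO3 deprotonates only the phenol (pKa about 10) and not the two primary alcohols (pKa about 16), so MeI methylates O-4 selectively; no stereocentre is touched.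

**Compound list**
1 | methyl sinapate, methyl (E)-3-(4-hydroxy-3,5-dimethoxyphenyl)prop-2-enoate | COC(=O)/C=C/c1cc(OC)c(O)c(OC)c1 | starting material
2 | (2R)-bornane-10,2-sultam, (1S)-(−)-2,10-camphorsultam, (3aS,6R,7aR) | O=S1(=O)C[C@@]23CC[C@@H](C2(C)C)C[C@H]3N1 | starting material
3 | (2R)-N-[(E)-3-(4-hydroxy-3,5-dimethoxyphenyl)prop-2-enoyl]bornane-10,2-sultam | O=S1(=O)C[C@@]23CC[C@@H](C2(C)C)C[C@H]3N1C(=O)/C=C/c1cc(OC)c(O)c(OC)c1 | intermediate
4 | methyl ferulate, methyl (E)-3-(4-hydroxy-3-methoxyphenyl)prop-2-enoate | COC(=O)/C=C/c1ccc(O)c(OC)c1 | starting material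
5 | phenoxyl radical of 3 (spin at O-4, C8 and the ring) | O=S1(=O)C[C@@]23CC[C@@H](C2(C)C)C[C@H]3N1C(=O)/C=C/c1cc(OC)c([O])c(OC)c1 | intermediate (not isolated)
6 | phenoxyl radical of 4 (spin at O-4, C5 and C8) | COC(=O)/C=C/c1ccc([O])c(OC)c1 | intermediate (not isolated)
7 | (2R)-N-[(2S)-3-(3,5-dimethoxy-4-oxocyclohexa-2,5-dien-1-ylidene)-2-{2-hydroxy-3-methoxy-5-[(E)-3-methoxy-3-oxoprop-1-enyl]phenyl}propanoyl]bornane-10,2-sultam (8–5' quinone methide) | COC1=CC(=C[C@@H](c2cc(/C=C/C(=O)OC)cc(OC)c2O)C(=O)N2[C@@H]3C[C@H]4CC[C@]3(CS2(=O)=O)C4(C)C)C=C(OC)C1=O | intermediate (not isolated)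
8 | (2R)-N-{[(2R,3R)-2-(4-hydroxy-3,5-dimethoxyphenyl)-7-methoxy-5-[(E)-3-methoxy-3-oxoprop-1-enyl]-2,3-dihydrobenzofuran-3-yl]carbonyl}bornane-10,2-sultam (trans) | COc1cc([C@@H]2Oc3c(OC)cc(/C=C/C(=O)OC)cc3[C@H]2C(=O)N2[C@@H]4C[C@H]5CC[C@]4(CS2(=O)=O)C5(C)C)cc(OC)c1O | intermediate
9 | 4-[(2R,3S)-3-(hydroxymethyl)-5-[(E)-3-hydroxyprop-1-enyl]-7-methoxy-2,3-dihydrobenzofuran-2-yl]-2,6-dimethoxyphenol | COc1cc([C@@H]2Oc3c(OC)cc(/C=C/CO)cc3[C@H]2CO)cc(OC)c1O | intermediate
10 | (−)-(7R,8S,7'E)-3,4,5,5'-tetramethoxy-4',7-epoxy-8,3'-neolign-7'-ene-9,9'-diol | COc1cc([C@@H]2Oc3c(OC)cc(/C=C/CO)cc3[C@H]2CO)cc(OC)c1OC | target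

**Totals**
Total step count: 4. Longest linear sequence: 4 steps (1 → 3 → 8 → 9 → 10).

**Steps most likely to fail, with fallbacks**

Step 2 (cross-selectivity and facial selectivity of the radical coupling). The likely problems are homodimers of each partner and 8–8 or 8–O–4 cross-products taking most of compound 3. The fallback sets out from compound 3 and comes back at compound 8. Compound 3 is oxidised under the same Ag2O conditions with vanillin (5 equiv) in place of compound 4. The vanillin radical has no side-chain radical site, so toward C8 of the sinapoyl radical its only carbon coupling site is C5. This gives (2R)-N-{[(2R,3R)-5-formyl-2-(4-hydroxy-3,5-dimethoxyphenyl)-7-methoxy-2,3-dihydrobenzofuran-3-yl]carbonyl}bornane-10,2-sultam F4. A Wittig olefination of this aldehyde with Ph3P=CHCO2Me (toluene, 60 °C, neutral, E-selective) then installs the acrylate and delivers compound 8.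

Step 1 (AlMe3 aminolysis of a cinnamate deactivated by its aluminium phenoxide). The fallback sets out from compound 2 and comes back at compound 3. Commercial sinapic acid is acetylated (Ac2O, pyridine) to (E)-3-(4-acetoxy-3,5-dimethoxyphenyl)prop-2-enoic acid F1. This is converted with (COCl)2 and catalytic DMF in CH2Cl2 into (E)-3-(4-acetoxy-3,5-dimethoxyphenyl)prop-2-enoyl chloride F2. Compound 2 is deprotonated with NaH in toluene and acylated with F2 to give (2R)-N-[(E)-3-(4-acetoxy-3,5-dimethoxyphenyl)prop-2-enoyl]bornane-10,2-sultam F3. Pyrrolidine in CH2Cl2 at 0 °C then removes only the phenolic acetate and returns compound 3.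

Step 3 (one-pot reduction of two different acyl groups beside a free phenol). The likely problems are the acyl sultam stopping at the aldehyde stage or partial 1,4-reduction. The fallback sets out from compound 8 and comes back at compound 9. The two reductions are separated. LiBH4 in THF at 0 °C cleaves only the N-acyl sultam and gives methyl (E)-3-[(2R,3S)-2-(4-hydroxy-3,5-dimethoxyphenyl)-3-(hydroxymethyl)-7-methoxy-2,3-dihydrobenzofuran-5-yl]prop-2-enoate F5, which is isolated. The remaining cinnamate ester is then reduced on its own with iBu2AlH in toluene at −78 °C to give compound 9.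

**Further compounds**
F1 | step 1 | (E)-3-(4-acetoxy-3,5-dimethoxyphenyl)prop-2-enoic acid | CC(=O)Oc1c(OC)cc(/C=C/C(=O)O)cc1OC
F2 | step 1 | (E)-3-(4-acetoxy-3,5-dimethoxyphenyl)prop-2-enoyl chloride | CC(=O)Oc1c(OC)cc(/C=C/C(Cl)=O)cc1OC
F3 | step 1 | (2R)-N-[(E)-3-(4-acetoxy-3,5-dimethoxyphenyl)prop-2-enoyl]bornane-10,2-sultam | O=S1(=O)C[C@@]23CC[C@@H](C2(C)C)C[C@H]3N1C(=O)/C=C/c1cc(OC)c(OC(C)=O)c(OC)c1
F4 | step 2 | (2R)-N-{[(2R,3R)-5-formyl-2-(4-hydroxy-3,5-dimethoxyphenyl)-7-methoxy-2,3-dihydrobenzofuran-3-yl]carbonyl}bornane-10,2-sultam | COc1cc([C@@H]2Oc3c(OC)cc(C=O)cc3[C@H]2C(=O)N2[C@@H]4C[C@H]5CC[C@]4(CS2(=O)=O)C5(C)C)cc(OC)c1O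
F5 | step 3 | methyl (E)-3-[(2R,3S)-2-(4-hydroxy-3,5-dimethoxyphenyl)-3-(hydroxymethyl)-7-methoxy-2,3-dihydrobenzofuran-5-yl]prop-2-enoate | COc1cc([C@@H]2Oc3c(OC)cc(/C=C/C(=O)OC)cc3[C@H]2CO)cc(OC)c1O
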